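**Plan**

- Feature: ring D is substituted at every carbon except C8, and lower C6 (bonded to upper C4) lies between the oxygenated carbons C5 and C7, with O1 on C8a. This 2-alkylresorcinol pattern is what a siloxyalkyne (C5, C6) and the vinylketene of a 3-alkoxycyclobutenone (C7, C8, C8a, C4a) assemble in one thermal operation.
- Retrosynthesis: after removal of four benzyl ethers and one silyl ether, ring D is cut at lower C6–C7 and C4a–C5 (C7–C8 opens and re-forms). This gives an upper flavan-4-yl siloxyalkyne (fragment 1) and a ring F-fused 3-alkoxycyclobutenone (fragment 2).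
- Fragment 1 is cut at C4–C≡C (one-carbon ynolate homologation of a C4 ester) and at C4–CO2Me back to (2S)-liquiritigenin. Fragment 2 is cut at O1–C8a (alkoxy exchange), across the four-membered ring (ketene + ynol ether), at C4–C4a (acetylide alkylation) and at C2–C3 (glycolate aldol).
- Forward order: rings A, C and B arrive with liquiritigenin; the lower chain is joined C2–C3, then C4–C4a; the cyclobutenone is added and ring F closed; ring D is formed last and unites the halves.
- Stereochemistry: upper C2 comes from natural (2S)-liquiritigenin; upper C4 is set by hydrogenation anti to the 2-aryl group (2,4-cis) and carried with retention through the ynolate 1,2-shift. Lower C2 and C3 come from an Evans syn-glycolate aldol, and ring F closes without breaking the C2–O bond.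

Key step: step 15

Assumption: (2S)-liquiritigenin 1 is bought as the enantiopure natural flavanone; since flavanones can racemise by reversible ring opening, the ee is to be checked by chiral HPLC at dibenzyl ether 2 and raised there by crystallisation if needed.

**Route**

Step 1
Reactants: 1 (2S)-liquiritigenin
Product: 2 (2S)-7-(benzyloxy)-2-[4-(benzyloxy)phenyl]chroman-4-one
Conditions: BnOH, PPh3, DIAD, THF, 0 °C → rt
Reagents that add atoms: benzyl alcohol (OCc1ccccc1)
Why: Double Mitsunobu etherification should benzylate both phenols under essentially neutral conditions, avoiding the carbonate or alkoxide bases that open 4'-hydroxyflavanones to chalcones and would erode C2.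

Step 2
Reactants: 2 (2S)-7-(benzyloxy)-2-[4-(benzyloxy)phenyl]chroman-4-one
Product: 3 (2S)-7-(benzyloxy)-2-[4-(benzyloxy)phenyl]-2H-chromen-4-yl trifluoromethanesulfonate
Conditions: Tf2O, 2,6-di-tert-butyl-4-methylpyridine, CH2Cl2, 0 °C → rt
Reagents that add atoms: triflic anhydride (O=S(=O)(OS(=O)(=O)C(F)(F)F)C(F)(F)F)
Why: Enol triflate formation by O-triflation of the aryl ketone and loss of H3 from the oxygen-stabilised triflyloxycarbenium ion needs no enolate, so E1cB opening of ring C cannot scramble C2.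

Step 3
Reactants: 3 (2S)-7-(benzyloxy)-2-[4-(benzyloxy)phenyl]-2H-chromen-4-yl trifluoromethanesulfonate
Product: 4 methyl (2S)-7-(benzyloxy)-2-[4-(benzyloxy)phenyl]-2H-chromene-4-carboxylate
Conditions: Pd(OAc)2 (cat.), dppp (cat.), CO (1 atm), MeOH, Et3N, DMF, 60 °C
Reagents that add atoms: carbon monoxide ([C-]#[O+]); methanol (CO)
Why: Palladium-catalysed alkoxycarbonylation of an enol triflate (oxidative addition to zerovalent palladium, CO insertion, methanolysis of the acyl complex) should install the C4 ester carbon cleanly.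

Step 4
Reactants: 4 methyl (2S)-7-(benzyloxy)-2-[4-(benzyloxy)phenyl]-2H-chromene-4-carboxylate
Product: 5 methyl (2S,4S)-7-(benzyloxy)-2-[4-(benzyloxy)phenyl]chromane-4-carboxylate (2,4-cis)
Conditions: H2 (1–4 atm), [Ir(cod)(PCy3)(py)]PF6 (cat.), CH2Cl2, rt
Reagents that add atoms: none
Why: Homogeneous iridium-catalysed hydrogenation reduces the trisubstituted, ester-conjugated C3=C4 bond without hydrogenolysis of the aryl benzyl ethers or the benzylic C2–O1 bond, and delivery of H2 to the face opposite the 2-aryl group should place the C4 ester cis to it (substrate control of the new C4 stereocentre).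

Step 5
Reactants: 5 methyl (2S,4S)-7-(benzyloxy)-2-[4-(benzyloxy)phenyl]chromane-4-carboxylate
Product: 8 triisopropyl({[(2S,4R)-7-(benzyloxy)-2-[4-(benzyloxy)phenyl]chroman-4-yl]ethynyl}oxy)silane (fragment 1), via dibromoketone enolate 6 (not isolated), via lithium ynolate 7 (not isolated)
Conditions: CH2Br2, LiTMP (lithium 2,2,6,6-tetramethylpiperidide), THF, –78 °C; LiN(SiMe3)2, –78 °C; n-BuLi, –78 °C → rt; i-Pr3SiCl, –78 → 0 °C
Reagents that add atoms: dibromomethane (BrCBr); triisopropylsilyl chloride (CC(C)[Si](Cl)(C(C)C)C(C)C)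
Why: In the Kowalski ester homologation LiCHBr2 adds to the ester, bromine–lithium exchange on enolate 6 gives a carbenoid whose flavan-4-yl group shifts to carbon with retention at C4 to form ynolate 7, and the bulky silyl chloride then silylates 7 on oxygen (the change of the C4 descriptor from S to R is only a priority change).

Step 6
Reactants: 9 (S)-4-benzyloxazolidin-2-one; 10 (benzyloxy)acetyl chloride
Product: 12 (S)-4-benzyl-3-[(benzyloxy)acetyl]oxazolidin-2-one, via lithium oxazolidinide 11 (not isolated)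
Conditions: n-BuLi, THF, –78 °C; then 10, –78 → 0 °C
Reagents that add atoms: none
Why: N-Acylation of the lithiated oxazolidinone with an acid chloride is the standard entry to the glycolyl imide.

Step 7
Reactants: 12 (S)-4-benzyl-3-[(benzyloxy)acetyl]oxazolidin-2-one; 13 4-(benzyloxy)benzaldehyde
Product: 16 (4S)-4-benzyl-3-[(2S,3R)-2-(benzyloxy)-3-[4-(benzyloxy)phenyl]-3-hydroxypropanoyl]oxazolidin-2-one, via Z-boron enolate 14 (not isolated), via boron aldolate 15 (not isolated)
Conditions: n-Bu2BOTf, Et3N, CH2Cl2, –78 → 0 °C; then 13, –78 → 0 °C; pH 7 buffer, MeOH, H2O2, 0 °C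
Reagents that add atoms: none
Why: In the Evans syn-glycolate aldol the Z-dibutylboron enolate reacts through a closed chair (Zimmerman–Traxler) transition state on the face away from the auxiliary benzyl group, which should set C2 (S) and C3 (R) together, i.e. the future lower C3 and C2 in their 2,3-cis relationship.

Step 8
Reactants: 16 (4S)-4-benzyl-3-[(2S,3R)-2-(benzyloxy)-3-[4-(benzyloxy)phenyl]-3-hydroxypropanoyl]oxazolidin-2-one
Product: 17 (4S)-4-benzyl-3-[(2S,3R)-2-(benzyloxy)-3-[4-(benzyloxy)phenyl]-3-[(triethylsilyl)oxy]propanoyl]oxazolidin-2-one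
Conditions: Et3SiCl, imidazole, DMF, 0 °C → rt
Reagents that add atoms: chlorotriethylsilane (CC[Si](Cl)(CC)CC)
Why: Silylation of the secondary benzylic alcohol masks it for the triflation, acetylide and ketene steps and can later be undone by fluoride without acid.

Step 9
Reactants: 17 (4S)-4-benzyl-3-[(2S,3R)-2-(benzyloxy)-3-[4-(benzyloxy)phenyl]-3-[(triethylsilyl)oxy]propanoyl]oxazolidin-2-one
Product: 18 (2R,3R)-2-(benzyloxy)-3-[4-(benzyloxy)phenyl]-3-[(triethylsilyl)oxy]propan-1-ol
Conditions: LiBH4, MeOH (1 equiv), Et2O, 0 °C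
Reagents that add atoms: none
Why: Reductive cleavage of the N-acyl oxazolidinone with LiBH4 releases the primary alcohol and the auxiliary without touching the α-stereocentre or the silyl ether.

Step 10
Reactants: 18 (2R,3R)-2-(benzyloxy)-3-[4-(benzyloxy)phenyl]-3-[(triethylsilyl)oxy]propan-1-ol
Product: 19 (2R,3R)-2-(benzyloxy)-3-[4-(benzyloxy)phenyl]-3-[(triethylsilyl)oxy]propyl trifluoromethanesulfonate
Conditions: Tf2O, 2,6-lutidine, CH2Cl2, –78 °C (used crude)
Reagents that add atoms: triflic anhydride (O=S(=O)(OS(=O)(=O)C(F)(F)F)C(F)(F)F)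
Why: Sulfonylation of the primary alcohol gives a triflate reactive enough for SN2 displacement at a β-alkoxy-branched carbon at low temperature.

Step 11
Reactants: 19 (2R,3R)-2-(benzyloxy)-3-[4-(benzyloxy)phenyl]-3-[(triethylsilyl)oxy]propyl trifluoromethanesulfonate; 20 ethoxyacetylene
Product: 22 triethyl{[(1R,2R)-2-(benzyloxy)-1-[4-(benzyloxy)phenyl]-5-ethoxypent-4-yn-1-yl]oxy}silane, via lithium ethoxyacetylide 21 (not isolated)
Conditions: n-BuLi, THF, –78 °C; then 19, DMPU, –78 → –20 °C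
Reagents that add atoms: none
Why: SN2 alkylation of a lithium alkoxyacetylide with a primary triflate forms the C4–C4a bond and delivers the internal ynol ether, which is stable to the basic medium.

Step 12
Reactants: 22 triethyl{[(1R,2R)-2-(benzyloxy)-1-[4-(benzyloxy)phenyl]-5-ethoxypent-4-yn-1-yl]oxy}silane
Product: 23 2-[(2R,3R)-2-(benzyloxy)-3-[4-(benzyloxy)phenyl]-3-[(triethylsilyl)oxy]propyl]-3-ethoxycyclobut-2-en-1-one
Conditions: ketene (gas from acetone pyrolysis, excess), CH2Cl2, 0 °C → rt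
Reagents that add atoms: ketene (C=C=O)
Why: In the thermal [2+2] cycloaddition of ketene to a 1-alkoxyalkyne the nucleophilic, alkyl-bearing alkyne carbon bonds to the ketene carbonyl carbon, so the side chain ends at C2 and a CH2 at C4 of the 3-ethoxycyclobutenone, the substitution fragment 2 needs.

Step 13
Reactants: 23 2-[(2R,3R)-2-(benzyloxy)-3-[4-(benzyloxy)phenyl]-3-[(triethylsilyl)oxy]propyl]-3-ethoxycyclobut-2-en-1-one
Product: 24 2-[(2R,3R)-2-(benzyloxy)-3-[4-(benzyloxy)phenyl]-3-hydroxypropyl]-3-ethoxycyclobut-2-en-1-one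
Conditions: HF·pyridine, pyridine, THF, 0 °C
Reagents that add atoms: none
Why: Buffered fluoride cleavage of the triethylsilyl ether frees the benzylic hydroxyl without an alkoxide that could attack the strained carbonyl.

Step 14
Reactants: 24 2-[(2R,3R)-2-(benzyloxy)-3-[4-(benzyloxy)phenyl]-3-hydroxypropyl]-3-ethoxycyclobut-2-en-1-one
Product: 25 (3R,4R)-4-(benzyloxy)-3-[4-(benzyloxy)phenyl]-2-oxabicyclo[4.2.0]oct-1(6)-en-7-one (fragment 2)
Conditions: PPTS (cat.), 5 Å MS, PhMe, 50 °C
Reagents that add atoms: none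
Why: In this acid-catalysed alkoxy exchange of a vinylogous ester the tethered hydroxyl adds to C3 of the protonated 3-ethoxycyclobutenone and ethanol is expelled into the sieves, closing six-membered ring F by addition–elimination without breaking the carbinol C–O bond, so the 2,3-cis configuration is retained.

Step 15
Reactants: 8 triisopropyl({[(2S,4R)-7-(benzyloxy)-2-[4-(benzyloxy)phenyl]chroman-4-yl]ethynyl}oxy)silane (fragment 1); 25 (3R,4R)-4-(benzyloxy)-3-[4-(benzyloxy)phenyl]-2-oxabicyclo[4.2.0]oct-1(6)-en-7-one (fragment 2)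
Product: 30 (2R,3R)-3-(benzyloxy)-2-[4-(benzyloxy)phenyl]-6-[(2S,4S)-7-(benzyloxy)-2-[4-(benzyloxy)phenyl]chroman-4-yl]-5-[(triisopropylsilyl)oxy]chroman-7-ol, via vinylketene 26 (not isolated), via spiro-cyclobutenone 27 (not isolated), via dienylketene 28 (not isolated), via cyclohexadienone 29 (not isolated)
Conditions: PhMe (degassed), 120 °C, sealed tube, argon
Reagents that add atoms: none
Why: Proposed new method: thermal conrotatory 4π opening of cyclobutenone 25, a substrate class (3-alkoxycyclobutenone annulated across C2–C3 to an oxygen ring) not yet tried in this chemistry, should give the s-cis-locked vinylketene 26, whose ketene carbon (future C7) is attacked by the nucleophilic, flavanyl-bearing alkyne carbon of 8 (future C6) while its α-carbon C4a bonds to the siloxy carbon (future C5) in a [2+2] cycloaddition to spiro-cyclobutenone 27; the closest known reaction type is the Danheiser benzannulation of monocyclic cyclobutenones with triisopropylsiloxyalkynes to resorcinol monosilyl ethers. A second, reversible 4π opening of 27 gives dienylketene 28, and ring D then closes by thermal disrotatory 6π-electrocyclisation between C7 and the exocyclic methylene C8 to cyclohexadienone 29, which tautomerises to the C7 phenol. No permanent stereocentre is created, since the spiro carbon C4a of 27 becomes aromatic, and the four existing stereocentres lie outside the reacting π-system and meet only neutral conditions. The step needs regioselectivity in the ketene–alkyne union, and the oxygen polarisation of the ynol silyl ether secures it (the carbon remote from oxygen is the nucleophile), so the flavanyl group must end at C6 between the C5 siloxy and C7 hydroxy carbons, giving the 4→6 and not the 4→8 linkage. Only the isomer of 28 with the ketene arm syn to the enol-ether methylene can cyclise, while the other re-closes to 27 and re-opens, which should funnel material to 30.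

Step 16
Reactants: 30 (2R,3R)-3-(benzyloxy)-2-[4-(benzyloxy)phenyl]-6-[(2S,4S)-7-(benzyloxy)-2-[4-(benzyloxy)phenyl]chroman-4-yl]-5-[(triisopropylsilyl)oxy]chroman-7-ol
Product: 31 (2R,3R)-3-(benzyloxy)-2-[4-(benzyloxy)phenyl]-6-[(2S,4S)-7-(benzyloxy)-2-[4-(benzyloxy)phenyl]chroman-4-yl]chromane-5,7-diol
Conditions: Bu4NF, AcOH, THF, 0 °C
Reagents that add atoms: none
Why: Fluoride cleavage of the aryl silyl ether, buffered with acetic acid so that the electron-rich resorcinol is not left as an air-sensitive phenoxide, frees the C5 hydroxyl.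

Step 17
Reactants: 31 (2R,3R)-3-(benzyloxy)-2-[4-(benzyloxy)phenyl]-6-[(2S,4S)-7-(benzyloxy)-2-[4-(benzyloxy)phenyl]chroman-4-yl]chromane-5,7-diol
Product: 32 (2R,3R)-6-[(2S,4S)-7-hydroxy-2-(4-hydroxyphenyl)chroman-4-yl]-2-(4-hydroxyphenyl)chromane-3,5,7-triol (target)
Conditions: H2 (1 atm), Pd(OH)2/C, THF/MeOH, rt
Reagents that add atoms: none
Why: Catalytic hydrogenolysis removes the three aryl benzyl ethers and the C3 alkyl benzyl ether under neutral conditions that the acid-labile flavan C2–O bonds and the interflavan C4–C6 bond are expected to survive.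

**Compound list**

1 | (2S)-liquiritigenin, (2S)-7-hydroxy-2-(4-hydroxyphenyl)chroman-4-one | Oc1ccc([C@@H]2CC(=O)c3ccc(O)cc3O2)cc1 | starting material
2 | (2S)-7-(benzyloxy)-2-[4-(benzyloxy)phenyl]chroman-4-one | c1ccccc1COc1ccc([C@@H]2CC(=O)c3ccc(OCc4ccccc4)cc3O2)cc1 | intermediate
3 | (2S)-7-(benzyloxy)-2-[4-(benzyloxy)phenyl]-2H-chromen-4-yl trifluoromethanesulfonate | c1ccccc1COc1ccc([C@@H]2C=C(OS(=O)(=O)C(F)(F)F)c3ccc(OCc4ccccc4)cc3O2)cc1 | intermediate
4 | methyl (2S)-7-(benzyloxy)-2-[4-(benzyloxy)phenyl]-2H-chromene-4-carboxylate | c1ccccc1COc1ccc([C@@H]2C=C(C(=O)OC)c3ccc(OCc4ccccc4)cc3O2)cc1 | intermediate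
5 | methyl (2S,4S)-7-(benzyloxy)-2-[4-(benzyloxy)phenyl]chromane-4-carboxylate (2,4-cis) | c1ccccc1COc1ccc([C@@H]2C[C@H](C(=O)OC)c3ccc(OCc4ccccc4)cc3O2)cc1 | intermediate
6 | lithium 2,2-dibromo-1-[(2S,4S)-7-(benzyloxy)-2-[4-(benzyloxy)phenyl]chroman-4-yl]ethen-1-olate | c1ccccc1COc1ccc([C@@H]2C[C@H](C([O-])=C(Br)Br)c3ccc(OCc4ccccc4)cc3O2)cc1.[Li+] | intermediate (not isolated)
7 | lithium 2-[(2S,4R)-7-(benzyloxy)-2-[4-(benzyloxy)phenyl]chroman-4-yl]ethyn-1-olate | c1ccccc1COc1ccc([C@@H]2C[C@H](C#C[O-])c3ccc(OCc4ccccc4)cc3O2)cc1.[Li+] | intermediate (not isolated)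
8 | triisopropyl({[(2S,4R)-7-(benzyloxy)-2-[4-(benzyloxy)phenyl]chroman-4-yl]ethynyl}oxy)silane (fragment 1, 2,4-cis) | c1ccccc1COc1ccc([C@@H]2C[C@H](C#CO[Si](C(C)C)(C(C)C)C(C)C)c3ccc(OCc4ccccc4)cc3O2)cc1 | intermediate
9 | (S)-4-benzyloxazolidin-2-one | O=C1N[C@@H](Cc2ccccc2)CO1 | starting material
10 | (benzyloxy)acetyl chloride | O=C(Cl)COCc1ccccc1 | starting material
11 | lithium (S)-4-benzyl-2-oxooxazolidin-3-ide | O=C1[N-][C@@H](Cc2ccccc2)CO1.[Li+] | intermediate (not isolated)
12 | (S)-4-benzyl-3-[(benzyloxy)acetyl]oxazolidin-2-one | O=C(COCc1ccccc1)N1[C@@H](Cc2ccccc2)COC1=O | intermediate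
13 | 4-(benzyloxy)benzaldehyde | O=Cc1ccc(OCc2ccccc2)cc1 | starting material
14 | (Z)-dibutylboron enolate of 12 | CCCCB(CCCC)O/C(=C\OCc1ccccc1)N1[C@@H](Cc2ccccc2)COC1=O | intermediate (not isolated)
15 | O-dibutylboryl aldolate of 16 | O=C(N1[C@@H](Cc2ccccc2)COC1=O)[C@@H](OCc1ccccc1)[C@@H](c1ccc(OCc2ccccc2)cc1)OB(CCCC)CCCC | intermediate (not isolated)
16 | (4S)-4-benzyl-3-[(2S,3R)-2-(benzyloxy)-3-[4-(benzyloxy)phenyl]-3-hydroxypropanoyl]oxazolidin-2-one | O=C(N1[C@@H](Cc2ccccc2)COC1=O)[C@@H](OCc1ccccc1)[C@@H](c1ccc(OCc2ccccc2)cc1)O | intermediate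
17 | (4S)-4-benzyl-3-[(2S,3R)-2-(benzyloxy)-3-[4-(benzyloxy)phenyl]-3-[(triethylsilyl)oxy]propanoyl]oxazolidin-2-one | O=C(N1[C@@H](Cc2ccccc2)COC1=O)[C@@H](OCc1ccccc1)[C@@H](c1ccc(OCc2ccccc2)cc1)O[Si](CC)(CC)CC | intermediate
18 | (2R,3R)-2-(benzyloxy)-3-[4-(benzyloxy)phenyl]-3-[(triethylsilyl)oxy]propan-1-ol | OC[C@@H](OCc1ccccc1)[C@@H](c1ccc(OCc2ccccc2)cc1)O[Si](CC)(CC)CC | intermediate
19 | (2R,3R)-2-(benzyloxy)-3-[4-(benzyloxy)phenyl]-3-[(triethylsilyl)oxy]propyl trifluoromethanesulfonate | FC(F)(F)S(=O)(=O)OC[C@@H](OCc1ccccc1)[C@@H](c1ccc(OCc2ccccc2)cc1)O[Si](CC)(CC)CC | intermediate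
20 | ethoxyacetylene | CCOC#C | starting material
21 | lithium ethoxyacetylide | CCOC#C[Li] | intermediate (not isolated)
22 | triethyl{[(1R,2R)-2-(benzyloxy)-1-[4-(benzyloxy)phenyl]-5-ethoxypent-4-yn-1-yl]oxy}silane | CCOC#CC[C@@H](OCc1ccccc1)[C@@H](c1ccc(OCc2ccccc2)cc1)O[Si](CC)(CC)CC | intermediate
23 | 2-[(2R,3R)-2-(benzyloxy)-3-[4-(benzyloxy)phenyl]-3-[(triethylsilyl)oxy]propyl]-3-ethoxycyclobut-2-en-1-one | O=C1CC(OCC)=C1C[C@@H](OCc1ccccc1)[C@@H](c1ccc(OCc2ccccc2)cc1)O[Si](CC)(CC)CC | intermediate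
24 | 2-[(2R,3R)-2-(benzyloxy)-3-[4-(benzyloxy)phenyl]-3-hydroxypropyl]-3-ethoxycyclobut-2-en-1-one | O=C1CC(OCC)=C1C[C@@H](OCc1ccccc1)[C@@H](c1ccc(OCc2ccccc2)cc1)O | intermediate
25 | (3R,4R)-4-(benzyloxy)-3-[4-(benzyloxy)phenyl]-2-oxabicyclo[4.2.0]oct-1(6)-en-7-one (fragment 2) | O=C1CC2=C1C[C@@H](OCc1ccccc1)[C@@H](c1ccc(OCc3ccccc3)cc1)O2 | intermediate
26 | vinylketene, (5R,6R)-5-(benzyloxy)-6-[4-(benzyloxy)phenyl]-2-methylidene-3-(oxomethylidene)oxane | O=C=C1C[C@@H](OCc2ccccc2)[C@@H](c2ccc(OCc3ccccc3)cc2)OC1=C | intermediate (not isolated)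
27 | spiro-cyclobutenone, (7R,8R)-8-(benzyloxy)-7-[4-(benzyloxy)phenyl]-2-[(2S,4S)-7-(benzyloxy)-2-[4-(benzyloxy)phenyl]chroman-4-yl]-5-methylidene-3-[(triisopropylsilyl)oxy]-6-oxaspiro[3.5]non-2-en-1-one, spiro carbon of either configuration | O=C1C([C@H]2C[C@@H](c3ccc(OCc4ccccc4)cc3)Oc3cc(OCc4ccccc4)ccc23)=C(O[Si](C(C)C)(C(C)C)C(C)C)C15C[C@@H](OCc2ccccc2)[C@@H](c2ccc(OCc3ccccc3)cc2)OC5=C | intermediate (not isolated)
28 | dienylketene, 2-[(2S,4S)-7-(benzyloxy)-2-[4-(benzyloxy)phenyl]chroman-4-yl]-3-[(5R,6R)-5-(benzyloxy)-6-[4-(benzyloxy)phenyl]-2-methylideneoxan-3-ylidene]-3-[(triisopropylsilyl)oxy]prop-1-en-1-one, ketene arm syn to the methylidene carbon | C=C1O[C@H](c2ccc(OCc3ccccc3)cc2)[C@H](OCc2ccccc2)C/C1=C(\O[Si](C(C)C)(C(C)C)C(C)C)/C([C@H]1C[C@@H](c2ccc(OCc3ccccc3)cc2)Oc2cc(OCc3ccccc3)ccc12)=C=O | intermediate (not isolated)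
29 | cyclohexadienone, (2R,3R)-3-(benzyloxy)-2-[4-(benzyloxy)phenyl]-6-[(2S,4S)-7-(benzyloxy)-2-[4-(benzyloxy)phenyl]chroman-4-yl]-5-[(triisopropylsilyl)oxy]-3,4-dihydro-2H-chromen-7(8H)-one | O=C1CC2=C(C[C@@H](OCc3ccccc3)[C@@H](c3ccc(OCc4ccccc4)cc3)O2)C(O[Si](C(C)C)(C(C)C)C(C)C)=C1[C@H]1C[C@@H](c2ccc(OCc3ccccc3)cc2)Oc2cc(OCc3ccccc3)ccc12 | intermediate (not isolated)
30 | (2R,3R)-3-(benzyloxy)-2-[4-(benzyloxy)phenyl]-6-[(2S,4S)-7-(benzyloxy)-2-[4-(benzyloxy)phenyl]chroman-4-yl]-5-[(triisopropylsilyl)oxy]chroman-7-ol | C(c5ccccc5)Oc1ccc([C@@H]2C[C@H](c3c(O)cc4c(c3O[Si](C(C)C)(C(C)C)C(C)C)C[C@@H](OCc5ccccc5)[C@@H](c3ccc(OCc5ccccc5)cc3)O4)c3ccc(OCc5ccccc5)cc3O2)cc1 | intermediate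
31 | (2R,3R)-3-(benzyloxy)-2-[4-(benzyloxy)phenyl]-6-[(2S,4S)-7-(benzyloxy)-2-[4-(benzyloxy)phenyl]chroman-4-yl]chromane-5,7-diol | C(c5ccccc5)Oc1ccc([C@@H]2C[C@H](c3c(O)cc4c(c3O)C[C@@H](OCc5ccccc5)[C@@H](c3ccc(OCc5ccccc5)cc3)O4)c3ccc(OCc5ccccc5)cc3O2)cc1 | intermediate
32 | (2R,3R)-6-[(2S,4S)-7-hydroxy-2-(4-hydroxyphenyl)chroman-4-yl]-2-(4-hydroxyphenyl)chromane-3,5,7-triol | Oc1ccc([C@@H]2C[C@H](c3c(O)cc4c(c3O)C[C@@H](O)[C@@H](c3ccc(O)cc3)O4)c3ccc(O)cc3O2)cc1 | target

**Step count and risks**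

Total step count: 17. Longest linear sequence: 12 steps (steps 6–14, then 15–17, from oxazolidinone 9).

Steps most likely to fail:

1. Step 15. The push–pull stabilised, ring-fused cyclobutenone may resist 4π opening below the temperature at which the siloxyalkyne survives, or the s-cis-locked vinylketene may dimerise before the hindered alkyne intercepts it. The fallback uses the known acid-catalysed condensation of a flavan-4-ol with a flavan-3-ol and gives up the benzannulation. It sets out from 1: reduction with NaBH4 in EtOH at 0 °C should give (2S,4S)-2-(4-hydroxyphenyl)chromane-4,7-diol F1. Ionisation of F1 in 0.1 M HCl in aqueous ethanol at rt in the presence of an excess of purchased (−)-epiafzelechin (Oc1cc(O)c2C[C@@H](O)[C@@H](c3ccc(O)cc3)Oc2c1) generates the C4 cation, which the phloroglucinol ring captures at C6 and C8. The 4→6-linked, 2,4-cis isomer is the target, so the fallback comes back to the route at 32. The price is low regio- and stereoselectivity, so separation on Sephadex LH-20 and by preparative HPLC would be needed.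

2. Step 5. Deprotonation of the acidic benzylic C4–H of the ester by LiCHBr2 or the amide bases may compete with carbonyl addition (ester enolisation, epimerisation towards the 2,4-trans series), and the carbenoid rearrangement may be incomplete. The fallback makes the ynolate by oxidation of an acetylide instead of by a 1,2-shift. It sets out from 5: reduction with i-Bu2AlH in CH2Cl2 at –78 °C should give (2S,4S)-7-(benzyloxy)-2-[4-(benzyloxy)phenyl]chromane-4-carbaldehyde F2. Corey–Fuchs olefination (CBr4, PPh3, CH2Cl2, 0 °C) gives (2S,4R)-7-(benzyloxy)-2-[4-(benzyloxy)phenyl]-4-(2,2-dibromoethenyl)chromane F3. Two equivalents of n-BuLi in THF at –78 °C convert F3 into the lithium acetylide of (2S,4R)-7-(benzyloxy)-2-[4-(benzyloxy)phenyl]-4-ethynylchromane F4. Oxidation of F4 with LiOOt-Bu (from t-BuOOH and LiN(SiMe3)2, –78 → 0 °C) gives the ynolate, so the fallback comes back to the route at 7, which is silylated as in step 5 to 8.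

3. Step 14. Acid may ionise the p-benzyloxybenzylic carbinol (epimerisation at lower C2), or the hydroxyl may attack the strained carbonyl and trigger retro-Claisen cleavage of the four-membered ring. The fallback forms the O1–C8a bond at the alkyne stage, before any cyclobutenone is present. It sets out from 22: Bu4NF in THF at 0 °C should give (1R,2R)-2-(benzyloxy)-1-[4-(benzyloxy)phenyl]-5-ethoxypent-4-yn-1-ol F5. A trace of PPTS in dry CH2Cl2 over molecular sieves at 0 °C protonates the ynol ether at its β-carbon, and 6-endo addition of the hydroxyl gives the cyclic ketene acetal (2R,3R)-3-(benzyloxy)-2-[4-(benzyloxy)phenyl]-6-ethoxy-3,4-dihydro-2H-pyran F6, used without purification. Ketene adds to F6 by [2+2] cycloaddition to give (3R,4R)-4-(benzyloxy)-3-[4-(benzyloxy)phenyl]-1-ethoxy-2-oxabicyclo[4.2.0]octan-7-one F7 (cis ring fusion, either face). Loss of ethanol from F7 under equilibrating conditions (catalytic PPTS, PhMe, rt) towards the fully substituted vinylogous ester brings the fallback back to the route at 25.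

**Further compounds**

F1 | step 15 | (2S,4S)-2-(4-hydroxyphenyl)chromane-4,7-diol | Oc1ccc([C@@H]2C[C@H](O)c3ccc(O)cc3O2)cc1
F2 | step 5 | (2S,4S)-7-(benzyloxy)-2-[4-(benzyloxy)phenyl]chromane-4-carbaldehyde | c1ccccc1COc1ccc([C@@H]2C[C@H](C=O)c3ccc(OCc4ccccc4)cc3O2)cc1
F3 | step 5 | (2S,4R)-7-(benzyloxy)-2-[4-(benzyloxy)phenyl]-4-(2,2-dibromoethenyl)chromane | c1ccccc1COc1ccc([C@@H]2C[C@H](C=C(Br)Br)c3ccc(OCc4ccccc4)cc3O2)cc1
F4 | step 5 | lithium acetylide of (2S,4R)-7-(benzyloxy)-2-[4-(benzyloxy)phenyl]-4-ethynylchromane | c1ccccc1COc1ccc([C@@H]2C[C@H](C#C[Li])c3ccc(OCc4ccccc4)cc3O2)cc1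
F5 | step 14 | (1R,2R)-2-(benzyloxy)-1-[4-(benzyloxy)phenyl]-5-ethoxypent-4-yn-1-ol | CCOC#CC[C@@H](OCc1ccccc1)[C@@H](c1ccc(OCc2ccccc2)cc1)O
F6 | step 14 | (2R,3R)-3-(benzyloxy)-2-[4-(benzyloxy)phenyl]-6-ethoxy-3,4-dihydro-2H-pyran | CCOC1=CC[C@@H](OCc2ccccc2)[C@@H](c2ccc(OCc3ccccc3)cc2)O1
F7 | step 14 | (3R,4R)-4-(benzyloxy)-3-[4-(benzyloxy)phenyl]-1-ethoxy-2-oxabicyclo[4.2.0]octan-7-one | CCOC12CC(=O)C1C[C@@H](OCc1ccccc1)[C@@H](c1ccc(OCc3ccccc3)cc1)O2
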